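**Assumption:** the target is (3S,6E)-1-(3,4-dihydroxyphenyl)-7-(4-hydroxyphenyl)hept-6-en-3-yl acetate (CIP: O > CH2CH2Ar > CH2CH2CH=CHAr > H gives S). (S)-1,2-Epoxy-5-hexene and 4-(tert-butyldimethylsilyloxy)styrene are taken as purchased. This is a paper route; none of it has been run.

## Retrosynthetic overview

1. Target ⇐ tris-TBS ether 12 by buffered fluoride desilylation; the alkyl acetate is already in place.
2. The (E)-styrene C6=C7 ⇐ cross-metathesis of terminal-alkene acetate 10 with 4-(TBSO)styrene 11.
3. The C3 stereocentre and the C1–C2 bond ⇐ Cu-catalysed opening of (S)-1,2-epoxy-5-hexene 7 by the 3,4-bis(TBSO)benzyl Grignard from 6; chirality is bought in the epoxide.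
4. Benzyl chloride 6 ⇐ 3,4-dihydroxybenzaldehyde 1 (silylation, reduction, chlorination).
5. No rings are formed; both arenes are purchased intact.

## Route

**Step 1**
Reactants: 1, 3,4-dihydroxybenzaldehyde; 2, tert-butyldimethylsilyl chloride
Product: 3, 3,4-bis(tert-butyldimethylsilyloxy)benzaldehyde
Conditions: TBSCl (2.4 equiv), imidazole (5 equiv), DMF, rt
Reagents that add atoms: TBSCl, CC(C)(C)[Si](C)(C)Cl
Why: Standard imidazole-mediated silylation of both phenols gives a fluoride-labile protecting group that tolerates Grignard, acylation and metathesis conditions.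

**Step 2**
Reactants: 3, 3,4-bis(TBSO)benzaldehyde
Product: 4, [3,4-bis(tert-butyldimethylsilyloxy)phenyl]methanol
Conditions: NaBH4, MeOH/THF, 0 °C, 30 min
Reagents that add atoms: none
Why: Borohydride reduction of the aldehyde; aryl silyl ethers survive short exposure at 0 °C.

**Step 3**
Reactants: 4, benzylic alcohol; 5, thionyl chloride
Product: 6, 4-(chloromethyl)-1,2-bis(tert-butyldimethylsilyloxy)benzene
Conditions: SOCl2, pyridine, CH2Cl2, 0 °C; used crude straight away
Reagents that add atoms: SOCl2, O=S(Cl)Cl
Why: Deoxychlorination via the chlorosulfite is fast for an electron-rich benzylic alcohol, and the pyridine buffer protects the aryl silyl ethers.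

**Step 4**
Reactants: 6, benzyl chloride (1.5 equiv); 7, (S)-1,2-epoxy-5-hexene [(S)-2-(but-3-en-1-yl)oxirane]
Product: 8, (S)-1-[3,4-bis(tert-butyldimethylsilyloxy)phenyl]hept-6-en-3-ol
Conditions: Mg (I2-activated), Et2O or 2-MeTHF, 0 °C, slow addition of 6; then CuI (10 mol %), −40 → 0 °C, add 7
Reagents that add atoms: (S)-1,2-epoxy-5-hexene, C=CCC[C@H]1CO1 (Mg is not retained)
Why: Cu-catalysed SN2 opening of the terminal epoxide by the benzylic Grignard occurs at the unsubstituted CH2, so the purchased C–O stereocentre is untouched; the descriptor stays S because the former epoxide CH2 (now CH2CH2Ar) still outranks the butenyl arm.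

**Step 5**
Reactants: 8, (S)-alcohol; 9, acetic anhydride
Product: 10, (S)-1-[3,4-bis(tert-butyldimethylsilyloxy)phenyl]hept-6-en-3-yl acetate
Conditions: Ac2O, pyridine, DMAP (cat.), CH2Cl2, rt
Reagents that add atoms: acetic anhydride, CC(=O)OC(C)=O
Why: DMAP-catalysed O-acylation takes place at oxygen with retention at C3, and the only free hydroxyl is the secondary alcohol.

**Step 6**
Reactants: 10, terminal-alkene acetate; 11, 4-(tert-butyldimethylsilyloxy)styrene (3 equiv)
Product: 12, (3S,6E)-1-[3,4-bis(tert-butyldimethylsilyloxy)phenyl]-7-[4-(tert-butyldimethylsilyloxy)phenyl]hept-6-en-3-yl acetate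
Conditions: Grubbs II (5 mol %), CH2Cl2, 40 °C, Ar sparge to remove ethylene
Reagents that add atoms: 4-(TBSO)styrene, C=Cc1ccc(O[Si](C)(C)C(C)(C)C)cc1 (supplies the ArCH= unit; ethylene is lost)
Why: Olefin cross-metathesis of an unhindered terminal alkene with excess styrene is thermodynamically E-selective (typically >20:1); the ester, silyl ethers and the remote stereocentre are inert to the Ru carbene.

**Step 7**
Reactants: 12, tris-TBS acetate
Product: 13, (3S,6E)-1-(3,4-dihydroxyphenyl)-7-(4-hydroxyphenyl)hept-6-en-3-yl acetate (target)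
Conditions: TBAF (3.5 equiv), AcOH (4 equiv), THF, 0 °C → rt, under Ar; NH4Cl work-up
Reagents that add atoms: none
Why: Aryl silyl ethers are cleaved rapidly by fluoride, and the acetic acid buffer keeps phenoxide levels low so the secondary acetate is neither cleaved nor transferred and the catechol is not oxidised.

## Compound list

1 | 3,4-dihydroxybenzaldehyde | O=Cc1ccc(O)c(O)c1 | starting material
2 | tert-butyldimethylsilyl chloride | CC(C)(C)[Si](C)(C)Cl | starting material (reagent)
3 | 3,4-bis(tert-butyldimethylsilyloxy)benzaldehyde | O=Cc1ccc(O[Si](C)(C)C(C)(C)C)c(O[Si](C)(C)C(C)(C)C)c1 | intermediate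
4 | [3,4-bis(tert-butyldimethylsilyloxy)phenyl]methanol | OCc1ccc(O[Si](C)(C)C(C)(C)C)c(O[Si](C)(C)C(C)(C)C)c1 | intermediate
5 | thionyl chloride | O=S(Cl)Cl | starting material (reagent)
6 | 4-(chloromethyl)-1,2-bis(tert-butyldimethylsilyloxy)benzene | ClCc1ccc(O[Si](C)(C)C(C)(C)C)c(O[Si](C)(C)C(C)(C)C)c1 | intermediate
7 | (S)-1,2-epoxy-5-hexene | C=CCC[C@H]1CO1 | starting material
8 | (S)-1-[3,4-bis(tert-butyldimethylsilyloxy)phenyl]hept-6-en-3-ol | O[C@@H](CCC=C)CCc1ccc(O[Si](C)(C)C(C)(C)C)c(O[Si](C)(C)C(C)(C)C)c1 | intermediate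
9 | acetic anhydride | CC(=O)OC(C)=O | starting material (reagent)
10 | (S)-1-[3,4-bis(tert-butyldimethylsilyloxy)phenyl]hept-6-en-3-yl acetate | CC(=O)O[C@@H](CCC=C)CCc1ccc(O[Si](C)(C)C(C)(C)C)c(O[Si](C)(C)C(C)(C)C)c1 | intermediate
11 | 4-(tert-butyldimethylsilyloxy)styrene | C=Cc1ccc(O[Si](C)(C)C(C)(C)C)cc1 | starting material
12 | (3S,6E)-1-[3,4-bis(TBSO)phenyl]-7-[4-(TBSO)phenyl]hept-6-en-3-yl acetate | CC(=O)O[C@@H](CC/C=C/c1ccc(O[Si](C)(C)C(C)(C)C)cc1)CCc1ccc(O[Si](C)(C)C(C)(C)C)c(O[Si](C)(C)C(C)(C)C)c1 | intermediate
13 | (3S,6E)-1-(3,4-dihydroxyphenyl)-7-(4-hydroxyphenyl)hept-6-en-3-yl acetate | CC(=O)O[C@@H](CC/C=C/c1ccc(O)cc1)CCc1ccc(O)c(O)c1 | target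

## Summary

Total steps: 7. Longest linear sequence: 7 (1 → 3 → 4 → 6 → 8 → 10 → 12 → 13; epoxide 7 and styrene 11 are purchased).

Steps most likely to fail, each with a fallback that changes the approach:

1. **Step 4 (with the labile chloride from step 3).** The electron-rich benzylic Grignard may undergo Wurtz homocoupling, and MgCl2 may open the epoxide to a chlorohydrin. Fallback: reverse the polarity. Couple 6 with allylMgBr to give the 4-aryl-1-butene, epoxidise with mCPBA, and resolve by Jacobsen hydrolytic kinetic resolution to the (R)-2-(2-arylethyl)oxirane. Open this with allylMgBr/CuI to reach the same (S)-alcohol 8; the descriptor changes only because the CIP priorities change.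

2. **Step 6.** Cross-metathesis may give styrene homodimer, incomplete conversion or E/Z mixtures. Fallback: ozonolyse the terminal alkene to the C6 aldehyde (with the alcohol silyl-protected, acetylating afterwards). Then build the styrene by Horner–Wadsworth–Emmons olefination with diethyl 4-(TBSO)benzylphosphonate, which is reliably E-selective.

3. **Step 7.** Triple desilylation may cause partial acetate loss or transfer to a phenoxide, or catechol oxidation. Fallback: change the protecting-group logic. Carry the phenols as acetates (4-acetoxystyrene in the metathesis; desilylate and peracetylate the catechol to give the tetraacetate). Finish with a chemoselective aryl-acetate cleavage (NH4OAc in aqueous MeOH, or lipase-mediated alcoholysis), which leaves the secondary alkyl acetate intact.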